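**Retrosynthetic overview**

1. The target is robinetinidol-(4α→8)-epigallocatechin 3-O-gallate. The last skeletal bond made is the interflavan C4(upper)–C8(lower) bond, by Friedel–Crafts alkylation of a benzyl-protected epigallocatechin gallate with the flavan-4-yl cation derived from (+)-dihydrorobinetin; global hydrogenolysis follows.
2. Lower unit, built de novo: gallate by esterification; C3 carbinol by cis-selective reduction of a flavan-3-one; ring C by closing the C4–C4a bond in a gold-catalysed alkyne oxidation/arene alkylation of an aryl propargyl ether; the ether by Mitsunobu inversion of an enantioenriched 1-arylpropargyl alcohol.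
3. Enabling feature: ring A of the lower unit is a phloroglucinol ring in which C4a lies ortho to O1 and O5 and para to O7, and before closure the two carbons ortho to O1 are equivalent. C4 is flanked by the oxygen-bearing C3, so the C3–C4 unit maps onto a terminal alkyne whose terminus is made electrophilic (alpha-oxo carbene) while C3 receives its oxygen.
4. Order of ring formation: lower ring C (step 4) is the only ring made; all aromatic rings and the upper ring C with its C2/C3 centres are bought; the halves are joined in step 10.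

Key step: step 4

Assumption: natural (2R,3R)-dihydrorobinetin and the benzylated building blocks are taken as purchasable, and (R,R)-ProPhenol is taken to deliver the alkynyl group to the Re face of the aldehyde; the sense of induction is to be confirmed on the product of step 1 (chiral HPLC, MTPA esters), and the (S,S)-ligand is used if it proves opposite.

**Route**

Step 1
Reactants: 1 3,4,5-tris(benzyloxy)benzaldehyde; 2 ethynyltrimethylsilane
Product: 3 (S)-1-[3,4,5-tris(benzyloxy)phenyl]-3-(trimethylsilyl)prop-2-yn-1-ol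
Conditions: Me2Zn (3 equiv), (R,R)-ProPhenol (10 mol%), toluene, 0 °C; then H2O
Reagents that add atoms: none
Why: Catalytic asymmetric alkynylation of an aryl aldehyde by an in situ alkynylzinc on a dinuclear zinc–ProPhenol template is well precedented and should set the carbinol centre (future C2 of the lower unit) by Re-face delivery of the alkynyl group.

Step 2
Reactants: 3 (S)-1-[3,4,5-tris(benzyloxy)phenyl]-3-(trimethylsilyl)prop-2-yn-1-ol
Product: 4 (R)-1-[3,4,5-tris(benzyloxy)phenyl]prop-2-yn-1-ol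
Conditions: K2CO3 (cat.), MeOH/THF, rt
Reagents that add atoms: none
Why: Base-catalysed methanolysis of the alkynyl C–Si bond (protodesilylation) leaves the carbinol centre and the benzyl ethers untouched; the descriptor changes from S to R only because the alkyne loses CIP priority.

Step 3
Reactants: 4 (R)-1-[3,4,5-tris(benzyloxy)phenyl]prop-2-yn-1-ol; 5 3,5-bis(benzyloxy)phenol
Product: 6 (S)-1,3-bis(benzyloxy)-5-({1-[3,4,5-tris(benzyloxy)phenyl]prop-2-yn-1-yl}oxy)benzene
Conditions: PPh3, DIAD, toluene, −20 °C to rt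
Reagents that add atoms: none
Why: Mitsunobu etherification, in which the phenol displaces the oxyphosphonium by SN2 with inversion, should turn the R carbinol into the S aryl ether that maps onto 2R of the lower unit, low temperature in toluene being chosen to suppress ionisation of the benzylic-propargylic centre.

Step 4
Reactants: 6 (S)-1,3-bis(benzyloxy)-5-({1-[3,4,5-tris(benzyloxy)phenyl]prop-2-yn-1-yl}oxy)benzene
Product: 8 (2R)-5,7-bis(benzyloxy)-2-[3,4,5-tris(benzyloxy)phenyl]chroman-3-one, via alpha-oxo gold carbene 7 (not isolated)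
Conditions: (Me4tBuXPhos)AuNTf2 (5 mol%), 2,6-dichloropyridine N-oxide (1.3 equiv), 1,2-dichloroethane, rt, argon; rapid filtration through neutral silica
Reagents that add atoms: 2,6-dichloropyridine N-oxide, [O-][n+]1c(Cl)cccc1Cl
Why: Cationic monovalent gold activates the terminal alkyne of 6, the N-oxide oxygen adds to the internal alkyne carbon (future C3) and N–O heterolysis releases 2,6-dichloropyridine to give the alpha-oxo gold carbene 7, so the formerly nucleophilic alkyne terminus (future C4) becomes electrophilic and can be joined to the nucleophilic arene carbon C4a, a union of two innately nucleophilic carbons by polarity reversal that also installs the C3 oxygen. The closest known reaction type is the gold-catalysed oxidative cyclisation of aryl propargyl ethers to chroman-3-ones. Ring C closes by a 6-exo-trig Friedel–Crafts-type attack of the ring A carbon ortho to O1 on the carbene carbon, followed by rearomatisation and protodeauration. No new stereocentre is formed, and C2 is not a reacting atom, so its configuration should be carried through because the medium is neutral and the by-product 2,6-dichloropyridine is essentially non-basic. The selectivity needed is trapping of the carbene by ring A and not by ring B (five-membered 2-indanone) or by a second N-oxide (over-oxidation): the ring A carbon is activated by three oxygen donors (ortho, ortho, para) and gives the six-membered ring, the bulky biaryl phosphine shields the carbene from intermolecular oxidation, and the two positions ortho to the ether oxygen are equivalent so only one regioisomer can form.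

Step 5
Reactants: 8 (2R)-5,7-bis(benzyloxy)-2-[3,4,5-tris(benzyloxy)phenyl]chroman-3-one
Product: 9 (2R,3R)-5,7-bis(benzyloxy)-2-[3,4,5-tris(benzyloxy)phenyl]chroman-3-ol (penta-O-benzyl-epigallocatechin)
Conditions: LiBH(sec-Bu)3 (L-Selectride, 1.5 equiv), THF, −78 °C; then H2O
Reagents that add atoms: none
Why: Bulky-hydride ketone reduction, in which equatorial attack on the flavan-3-one should give the axial 3-hydroxyl cis to the equatorial C2 aryl group (2R,3R), a selectivity with direct precedent on benzylated flavan-3-ones.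

Step 6
Reactants: 9 (2R,3R)-5,7-bis(benzyloxy)-2-[3,4,5-tris(benzyloxy)phenyl]chroman-3-ol; 10 3,4,5-tris(benzyloxy)benzoic acid
Product: 11 (2R,3R)-5,7-bis(benzyloxy)-2-[3,4,5-tris(benzyloxy)phenyl]chroman-3-yl 3,4,5-tris(benzyloxy)benzoate (octa-O-benzyl-epigallocatechin gallate)
Conditions: DCC, DMAP, CH2Cl2, rt
Reagents that add atoms: none
Why: Steglich esterification of the axial secondary alcohol with the protected gallic acid installs the gallate on the lower 3-oxygen only, without touching a stereocentre.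

Step 7
Reactants: 12 (+)-dihydrorobinetin, (2R,3R)-3,7-dihydroxy-2-(3,4,5-trihydroxyphenyl)chroman-4-one
Product: 13 (2R,3R)-7-(benzyloxy)-3-hydroxy-2-[3,4,5-tris(benzyloxy)phenyl]chroman-4-one
Conditions: BnBr (4.4 equiv), K2CO3, DMF, rt, argon
Reagents that add atoms: benzyl bromide, BrCc1ccccc1
Why: Williamson etherification of the four phenolic hydroxyls under weak base leaves the aliphatic 3-OH free and, at room temperature, should not open or epimerise the dihydroflavonol ring.

Step 8
Reactants: 13 (2R,3R)-7-(benzyloxy)-3-hydroxy-2-[3,4,5-tris(benzyloxy)phenyl]chroman-4-one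
Product: 14 (2R,3S,4R)-7-(benzyloxy)-2-[3,4,5-tris(benzyloxy)phenyl]chromane-3,4-diol
Conditions: NaBH4, THF/MeOH, 0 °C; then H2O
Reagents that add atoms: none
Why: Borohydride reduction of the aryl ketone, in which axial hydride delivery should give mainly the all-equatorial 2,3-trans-3,4-trans diol; the C4 configuration is in any case erased by ionisation in step 10.

Step 9
Reactants: 14 (2R,3S,4R)-7-(benzyloxy)-2-[3,4,5-tris(benzyloxy)phenyl]chromane-3,4-diol
Product: 15 (2R,3S,4R)-3,4,7-tris(benzyloxy)-2-[3,4,5-tris(benzyloxy)phenyl]chromane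
Conditions: NaH (2.5 equiv), BnBr (2.5 equiv), Bu4NI (cat.), DMF, 0 °C to rt
Reagents that add atoms: benzyl bromide, BrCc1ccccc1
Why: Williamson benzylation of both alkoxides caps the 3-OH for the rest of the route and turns the 4-oxygen into a benzylic ether that a Lewis acid can ionise.

Step 10
Reactants: 15 (2R,3S,4R)-3,4,7-tris(benzyloxy)-2-[3,4,5-tris(benzyloxy)phenyl]chromane; 11 octa-O-benzyl-epigallocatechin gallate (1.5 equiv)
Product: 17 3-O-benzyl-7,3',4',5'-tetra-O-benzylrobinetinidol-(4α→8)-[5,7,3',4',5'-penta-O-benzyl-epigallocatechin 3-O-(3,4,5-tri-O-benzyl)gallate], via flavan-4-yl cation 16 (not isolated)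
Conditions: Me3SiOTf (0.2 equiv), CH2Cl2, −78 to −40 °C; Et3N quench
Reagents that add atoms: none
Why: Lewis acid ionisation of the 4-benzyloxy group gives the 7-alkoxy-stabilised benzylic cation 16, which should undergo Friedel–Crafts alkylation by C8 of ring A of 11 (between O1 and 7-OBn, the most nucleophilic and least hindered carbon of a benzylated flavan), the nucleophile approaching anti to the 3-benzyloxy group so that the new C4 centre is 3,4-trans (4S, 4α).

Step 11
Reactants: 17 per-benzylated dimer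
Product: 18 robinetinidol-(4α→8)-epigallocatechin 3-O-gallate (target)
Conditions: H2 (1 atm), Pd(OH)2/C, THF/MeOH/H2O, rt; filtration, lyophilisation
Reagents that add atoms: none
Why: Hydrogenolysis of all thirteen benzyl ethers over Pd(OH)2/C is standard for benzylated proanthocyanidin gallates and should leave the ester, the benzylic ring C–O bonds and the interflavan C–C bond intact.

**Compound list**

1 | 3,4,5-tris(benzyloxy)benzaldehyde | O=Cc1cc(OCc2ccccc2)c(OCc2ccccc2)c(OCc2ccccc2)c1 | starting material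
2 | ethynyltrimethylsilane | C#C[Si](C)(C)C | starting material
3 | (S)-1-[3,4,5-tris(benzyloxy)phenyl]-3-(trimethylsilyl)prop-2-yn-1-ol | O[C@H](C#C[Si](C)(C)C)c1cc(OCc2ccccc2)c(OCc2ccccc2)c(OCc2ccccc2)c1 | intermediate
4 | (R)-1-[3,4,5-tris(benzyloxy)phenyl]prop-2-yn-1-ol | O[C@H](C#C)c1cc(OCc2ccccc2)c(OCc2ccccc2)c(OCc2ccccc2)c1 | intermediate
5 | 3,5-bis(benzyloxy)phenol | Oc1cc(OCc2ccccc2)cc(OCc2ccccc2)c1 | starting material
6 | (S)-1,3-bis(benzyloxy)-5-({1-[3,4,5-tris(benzyloxy)phenyl]prop-2-yn-1-yl}oxy)benzene | c1ccccc1COc1cc(OCc2ccccc2)cc(O[C@@H](C#C)c2cc(OCc3ccccc3)c(OCc3ccccc3)c(OCc3ccccc3)c2)c1 | intermediate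
7 | alpha-oxo gold carbene, [(Me4tBuXPhos)Au=CH–C(=O)–CH(OAr)Ar']NTf2 with the S-configured ether carbon of 6 | O=C(C=[Au][P+](C(C)(C)C)(C(C)(C)C)c1c(C)c(C)c(C)c(C)c1-c1c(C(C)C)cc(C(C)C)cc1C(C)C)[C@H](Oc1cc(OCc2ccccc2)cc(OCc2ccccc2)c1)c1cc(OCc2ccccc2)c(OCc2ccccc2)c(OCc2ccccc2)c1.[N-](S(=O)(=O)C(F)(F)F)S(=O)(=O)C(F)(F)F | intermediate
8 | (2R)-5,7-bis(benzyloxy)-2-[3,4,5-tris(benzyloxy)phenyl]chroman-3-one | O=C1Cc2c(OCc3ccccc3)cc(OCc3ccccc3)cc2O[C@@H]1c1cc(OCc2ccccc2)c(OCc2ccccc2)c(OCc2ccccc2)c1 | intermediate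
9 | (2R,3R)-5,7-bis(benzyloxy)-2-[3,4,5-tris(benzyloxy)phenyl]chroman-3-ol | O[C@@H]1Cc2c(OCc3ccccc3)cc(OCc3ccccc3)cc2O[C@@H]1c1cc(OCc2ccccc2)c(OCc2ccccc2)c(OCc2ccccc2)c1 | intermediate
10 | 3,4,5-tris(benzyloxy)benzoic acid | O=C(O)c1cc(OCc2ccccc2)c(OCc2ccccc2)c(OCc2ccccc2)c1 | starting material
11 | (2R,3R)-5,7-bis(benzyloxy)-2-[3,4,5-tris(benzyloxy)phenyl]chroman-3-yl 3,4,5-tris(benzyloxy)benzoate | O=C(O[C@@H]1Cc2c(OCc3ccccc3)cc(OCc3ccccc3)cc2O[C@@H]1c1cc(OCc2ccccc2)c(OCc2ccccc2)c(OCc2ccccc2)c1)c1cc(OCc2ccccc2)c(OCc2ccccc2)c(OCc2ccccc2)c1 | intermediate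
12 | (+)-dihydrorobinetin, (2R,3R)-3,7-dihydroxy-2-(3,4,5-trihydroxyphenyl)chroman-4-one | O=C1c2ccc(O)cc2O[C@H](c2cc(O)c(O)c(O)c2)[C@H]1O | starting material
13 | (2R,3R)-7-(benzyloxy)-3-hydroxy-2-[3,4,5-tris(benzyloxy)phenyl]chroman-4-one | O=C1c2ccc(OCc3ccccc3)cc2O[C@H](c2cc(OCc3ccccc3)c(OCc3ccccc3)c(OCc3ccccc3)c2)[C@H]1O | intermediate
14 | (2R,3S,4R)-7-(benzyloxy)-2-[3,4,5-tris(benzyloxy)phenyl]chromane-3,4-diol | O[C@@H]1c2ccc(OCc3ccccc3)cc2O[C@H](c2cc(OCc3ccccc3)c(OCc3ccccc3)c(OCc3ccccc3)c2)[C@H]1O | intermediate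
15 | (2R,3S,4R)-3,4,7-tris(benzyloxy)-2-[3,4,5-tris(benzyloxy)phenyl]chromane | c1ccccc1CO[C@@H]1c2ccc(OCc3ccccc3)cc2O[C@H](c2cc(OCc3ccccc3)c(OCc3ccccc3)c(OCc3ccccc3)c2)[C@H]1OCc1ccccc1 | intermediate
16 | (2R,3S)-3,7-bis(benzyloxy)-2-[3,4,5-tris(benzyloxy)phenyl]chroman-4-ylium triflate | [CH+]1c2ccc(OCc3ccccc3)cc2O[C@H](c2cc(OCc3ccccc3)c(OCc3ccccc3)c(OCc3ccccc3)c2)[C@H]1OCc1ccccc1.[O-]S(=O)(=O)C(F)(F)F | intermediate
17 | per-benzylated dimer, upper unit (2R,3S,4S), lower unit (2R,3R), thirteen benzyl ethers | O=C(O[C@@H]1Cc2c(OCc3ccccc3)cc(OCc3ccccc3)c([C@@H]3c4ccc(OCc5ccccc5)cc4O[C@H](c4cc(OCc5ccccc5)c(OCc5ccccc5)c(OCc5ccccc5)c4)[C@H]3OCc3ccccc3)c2O[C@@H]1c1cc(OCc2ccccc2)c(OCc2ccccc2)c(OCc2ccccc2)c1)c1cc(OCc2ccccc2)c(OCc2ccccc2)c(OCc2ccccc2)c1 | intermediate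
18 | robinetinidol-(4α→8)-epigallocatechin 3-O-gallate | O=C(O[C@@H]1Cc2c(O)cc(O)c([C@@H]3c4ccc(O)cc4O[C@H](c4cc(O)c(O)c(O)c4)[C@H]3O)c2O[C@@H]1c1cc(O)c(O)c(O)c1)c1cc(O)c(O)c(O)c1 | target

**Step count**

Total steps: 11. Longest linear sequence: 8 steps (steps 1–6, 10, 11); the upper unit is a 3-step branch (steps 7–9).

**Steps most likely to fail, with fallbacks**

Step 4 (key step). The gold carbene may be diverted: attack by ring B, a second oxidation by the N-oxide, or partial loss of the C2 configuration in the enolisable ketone during reaction or isolation. The fallback sets out from 6 and returns at 8; it closes the same C4–C4a bond without the oxidant and adds the oxygen separately. Gold-catalysed 6-endo-dig hydroarylation of 6 with [(JohnPhos)Au(MeCN)]SbF6 in CH2Cl2 at rt should give (2S)-5,7-bis(benzyloxy)-2-[3,4,5-tris(benzyloxy)phenyl]-2H-chromene F1. Hydroboration–oxidation (BH3·THF, then NaOH/H2O2) should place boron on C3 anti to the C2 aryl group and give the 2,3-trans alcohol (2R,3S)-5,7-bis(benzyloxy)-2-[3,4,5-tris(benzyloxy)phenyl]chroman-3-ol F2. Dess–Martin periodinane in CH2Cl2 then gives ketone 8, which is reduced at once as in step 5.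

Step 3. Ionisation of the electron-rich benzylic-propargylic oxyphosphonium may compete with SN2 displacement and erode the enantiopurity of the ether. The fallback sets out from 1 and returns at 9; it gives up stereospecific substitution and sets C2 and C3 together by dynamic kinetic resolution. Addition of HC≡CMgBr to 1 (THF, 0 °C) gives racemic 1-[3,4,5-tris(benzyloxy)phenyl]prop-2-yn-1-ol F3. Mitsunobu etherification with 5 under the conditions of step 3 gives racemic 1,3-bis(benzyloxy)-5-({1-[3,4,5-tris(benzyloxy)phenyl]prop-2-yn-1-yl}oxy)benzene F4. The conditions of step 4 give racemic 5,7-bis(benzyloxy)-2-[3,4,5-tris(benzyloxy)phenyl]chroman-3-one F5. Asymmetric hydrogenation under base (RuCl2[(R)-SDP][(S,S)-DPEN] or its mirror image, whichever is matched to the 2R ketone, KOtBu, i-PrOH, H2), a reaction type known for racemic alpha-aryl and alpha-aryloxy cyclic ketones, should epimerise C2 through the enolate and reduce only the 2R ketone to the cis alcohol 9.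

Step 10. Facial selectivity at the cationic C4 may be poor (4β isomer), attack may occur through C6 of the nucleophile, or the cation may self-condense. The fallback sets out from 11 and 12 and returns at 18; it replaces the Lewis-acid coupling of protected partners by a protecting-group-free condensation in dilute aqueous acid. Hydrogenolysis of 11 (H2, Pd(OH)2/C, THF/MeOH) gives (−)-epigallocatechin 3-O-gallate F6. Reduction of 12 with NaBH4 in EtOH/H2O gives (2R,3S,4R)-2-(3,4,5-trihydroxyphenyl)chromane-3,4,7-triol (leucorobinetinidin) F7. F7 and an excess of F6 in 0.1 M aqueous HCl at rt should condense through the 7-hydroxy-stabilised cation to give 18 directly, the 3,4-trans (4→8) isomer being separated on Sephadex LH-20 and by preparative HPLC.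

**Further compounds**

F1 | step 4 | (2S)-5,7-bis(benzyloxy)-2-[3,4,5-tris(benzyloxy)phenyl]-2H-chromene | C1=Cc2c(OCc3ccccc3)cc(OCc3ccccc3)cc2O[C@@H]1c1cc(OCc2ccccc2)c(OCc2ccccc2)c(OCc2ccccc2)c1
F2 | step 4 | (2R,3S)-5,7-bis(benzyloxy)-2-[3,4,5-tris(benzyloxy)phenyl]chroman-3-ol | O[C@H]1Cc2c(OCc3ccccc3)cc(OCc3ccccc3)cc2O[C@@H]1c1cc(OCc2ccccc2)c(OCc2ccccc2)c(OCc2ccccc2)c1
F3 | step 3 | racemic 1-[3,4,5-tris(benzyloxy)phenyl]prop-2-yn-1-ol | OC(C#C)c1cc(OCc2ccccc2)c(OCc2ccccc2)c(OCc2ccccc2)c1
F4 | step 3 | racemic 1,3-bis(benzyloxy)-5-({1-[3,4,5-tris(benzyloxy)phenyl]prop-2-yn-1-yl}oxy)benzene | C#CC(Oc1cc(OCc2ccccc2)cc(OCc2ccccc2)c1)c1cc(OCc2ccccc2)c(OCc2ccccc2)c(OCc2ccccc2)c1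
F5 | step 3 | racemic 5,7-bis(benzyloxy)-2-[3,4,5-tris(benzyloxy)phenyl]chroman-3-one | O=C1Cc2c(OCc3ccccc3)cc(OCc3ccccc3)cc2OC1c1cc(OCc2ccccc2)c(OCc2ccccc2)c(OCc2ccccc2)c1
F6 | step 10 | (−)-epigallocatechin 3-O-gallate | O=C(O[C@@H]1Cc2c(O)cc(O)cc2O[C@@H]1c1cc(O)c(O)c(O)c1)c1cc(O)c(O)c(O)c1
F7 | step 10 | (2R,3S,4R)-2-(3,4,5-trihydroxyphenyl)chromane-3,4,7-triol (leucorobinetinidin) | O[C@@H]1c2ccc(O)cc2O[C@H](c2cc(O)c(O)c(O)c2)[C@H]1O
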